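The synthesis rests on cutting ring A at C1–C2. In the target the carbinol carbon C2 lies between two methylenes, C1 and C3, and each of these is bonded to a quaternary carbon (C10, C4). A carbanion at C1 is therefore neopentyl, has no β-hydrogen and cannot eliminate. Iodine–lithium exchange at a C10 iodomethyl group, followed by attack on an N-methoxy-N-methylamide at C2 of the C4 arm, closes ring A and gives the C2 ketone of the cis-decalin in one operation. The precursor is a ring B cyclohexene whose C1, C4 and O6 substituents are all cis. It comes from a Birch-derived dienone by Ireland–Claisen transfer, selenolactonisation and lactone alkylation.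

Key step: step 22

Convention: labdane numbering is used (ring A = C1–C5, C10; ring B = C5–C10; C11–C12 on C9; C17 on C8; C18 and C19 on C4; C20 on C10). β is the face of the C20 methyl group and α the opposite face. The target is (2R,4S,5S,6S,10S): 2α-OH, 4α-CH3, 4β-CH2OAc, 5β-H, 6α-OH, 10β-CH3. This is a cis-fused decalin.

Assumption: the potassium enolate of the (S)-amide is taken to be methylated on the Re face of C10. This is the sense known for 2-alkylbenzamides of this auxiliary and corresponds to (10S).

Step 1
Reactants: 1 2,3-dimethylbenzoic acid; 2 (S)-2-(methoxymethyl)pyrrolidine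
Product: 4 (S)-(2,3-dimethylphenyl)[2-(methoxymethyl)pyrrolidin-1-yl]methanone, via acid chloride 3 (not isolated)
Conditions: SOCl2, cat. DMF, toluene, 70 °C; evaporate; 2, Et3N, CH2Cl2, 0 °C to rt
Reagents that add atoms: none
Why: Amide formation through the acid chloride (Schotten–Baumann type) is routine for an ortho-substituted benzoic acid and does not touch the pyrrolidine stereocentre.

Step 2
Reactants: 4 benzamide; 5 formaldehyde (gas, cracked from paraformaldehyde)
Product: 7 (S)-[2-(2-hydroxyethyl)-3-methylphenyl][2-(methoxymethyl)pyrrolidin-1-yl]methanone, via benzylic lithium 6 (not isolated)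
Conditions: LDA, THF, −78 °C; CH2O (g), −78 °C; H2O
Reagents that add atoms: none
Why: Lateral lithiation works because the tertiary amide acidifies and coordinates only at the ortho methyl group (C11), and hydroxymethylation of the benzylic anion installs C12 while the ring is still aromatic, which avoids any later γ-functionalisation of a dienone.

Step 3
Reactants: 7 hydroxyethyl benzamide
Product: 8 TBS ether of 7
Conditions: TBSCl, imidazole, DMF, rt
Reagents that add atoms: tert-butyldimethylsilyl chloride, CC(C)(C)[Si](C)(C)Cl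
Why: Silyl ether formation on a primary alcohol gives a TBS ether that survives dissolving metal and strong base and stops the alcohol from lactonising onto the amide.

Step 4
Reactants: 8 silylated benzamide; 9 iodomethane
Product: 11 (10S)-diene amide, via potassium amide enolate 10 (not isolated)
Conditions: K (2.2 equiv), NH3(l)/THF, t-BuOH (1.0 equiv), −78 °C; 9, −78 °C to rt; H2O
Reagents that add atoms: none
Why: In this Birch reductive alkylation, two-electron reduction and para protonation (C7) give the chelated amide enolate 10, which iodomethane attacks at C10 on the Re face, so the auxiliary sets C10 as S and leaves the C5=C6 and C8=C9 bonds in place.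

Step 5
Reactants: 11 diene amide
Product: 12 (10S)-dienyl methanol (C1–OH)
Conditions: LDA, BH3·NH3, THF, 0 °C (forms LiH2N·BH3); 11, 0 °C to rt; H2O
Reagents that add atoms: none
Why: Reduction of a tertiary amide to the primary alcohol with lithium amidotrihydroborate, a small and strongly nucleophilic hydride known to work on α-quaternary amides, removes the auxiliary early, when C10 is flanked only by sp2 carbons.

Step 6
Reactants: 12 dienyl methanol
Product: 13 C1 PMB ether
Conditions: NaH, 4-methoxybenzyl chloride, Bu4NI (cat.), THF/DMF, 0 °C to rt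
Reagents that add atoms: 4-methoxybenzyl chloride, COc1ccc(CCl)cc1
Why: Williamson ether synthesis gives a PMB ether that masks C1–OH through base, hydride and radical steps and is later removed oxidatively without touching silyl ethers.

Step 7
Reactants: 13 diene PMB ether
Product: 14 (10S)-cross-conjugated dienone (C7 ketone)
Conditions: pyridinium dichromate (C5H5NH)2Cr2O7, t-BuOOH, Celite, benzene, 10 °C to rt
Reagents that add atoms: tert-butyl hydroperoxide, CC(C)(C)OO
Why: Allylic oxidation with chromate/hydroperoxide attacks the doubly allylic C7 methylene, by far the weakest C–H bond, and gives a 4,4-disubstituted dienone that cannot aromatise.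

Step 8
Reactants: 14 dienone
Product: 15 (7R,10S)-dienol (7α-OH, cis to the C1 arm)
Conditions: (S)-2-methyl-CBS-oxazaborolidine (0.3 equiv), catecholborane, toluene, −78 °C; MeOH, aq. NaHCO3
Reagents that add atoms: none
Why: In this Corey–Bakshi–Shibata reduction the (S)-catalyst treats the methyl-bearing C8 side as the large group and delivers hydride to the β face of C7, which is also the less hindered face (methyl versus CH2OPMB on C10), so reagent and substrate control are matched and should give the 7α-alcohol.

Step 9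
Reactants: 15 dienol; 16 propionic anhydride
Product: 17 7α-propionate
Conditions: 16, Et3N, DMAP (cat.), CH2Cl2, 0 °C
Reagents that add atoms: none
Why: DMAP-catalysed acylation under basic conditions esterifies the doubly allylic alcohol without the ionisation that acid would cause (dienol–benzene rearrangement).

Step 10
Reactants: 17 dienyl propionate
Product: 20 diene acid (C4–C5 bond on the α face; C4 epimers), via silyl ketene acetal 18 (not isolated), via trimethylsilyl ester 19 (not isolated)
Conditions: LDA, THF, −78 °C; Me3SiCl, −78 °C to rt; H2O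
Reagents that add atoms: none
Why: In the Ireland–Claisen rearrangement the suprafacial [3,3] shift carries the α configuration of the C7–O bond over to the new C4–C5 bond, so C4 ends up cis to C1 on the more hindered face, the fully substituted C9 is no competitor, and the C4 epimers are of no consequence because C4 is planarised in step 13.

Step 11
Reactants: 20 diene acid
Product: 21 7β-phenylselanyl 19,6α-lactone
Conditions: Et3N, CH2Cl2, −78 °C; PhSeCl
Reagents that add atoms: benzeneselenenyl chloride, Cl[Se]c1ccccc1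
Why: In this phenylselenolactonisation (5-exo, anti addition) a reversibly formed seleniranium ion on the β face of the less hindered C6=C7 bond is trapped by the carboxylate held on the α face, so oxygen goes to C6 and cis to C4, which hydroboration of this diene would not achieve since boron prefers allylic C7 and the β face.

Step 12
Reactants: 21 selenolactone
Product: 22 cis-fused 19,6α-lactone (C7 methylene, C8=C9 restored)
Conditions: Bu3SnH, AIBN (cat.), toluene, 80 °C
Reagents that add atoms: none
Why: In this radical deselenation (tin hydride chain) the C7–C8–C9 allyl radical takes hydrogen at the secondary, open C7 and not at the tertiary C9 next to quaternary C10, which restores the tetrasubstituted C8=C9 bond.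

Step 13
Reactants: 22 lactone; 23 allyl bromide
Product: 25 (4S)-allyl methyl lactone, via lithium lactone enolate 24 (not isolated)
Conditions: LDA, THF, −78 °C; 23, DMPU, −78 to −20 °C; H2O
Reagents that add atoms: none
Why: In this lactone enolate alkylation the cis-fused bicycle exposes only its convex face (the side of H5), the concave face being covered by C10 and its α-CH2OPMB arm, so the allyl group (C3, C2 and one carbon to be cut off) enters syn to H5 and fixes C4 as S.

Step 14
Reactants: 25 allyl lactone
Product: 26 C19,C6 diol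
Conditions: LiAlH4, Et2O, 0 °C; H2O
Reagents that add atoms: none
Why: Hydride reduction of the lactone frees the primary C19–OH and the secondary 6α-OH with no change at any stereocentre, and ethers and alkenes are inert.

Step 15
Reactants: 26 diol
Product: 27 C19 TBS ether
Conditions: TBSCl (1.05 equiv), imidazole, CH2Cl2, 0 °C
Reagents that add atoms: tert-butyldimethylsilyl chloride, CC(C)(C)[Si](C)(C)Cl
Why: Silylation is selective because the primary C19–OH reacts well before the secondary C6–OH, which is flanked by C5 and its quaternary neighbour.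

Step 16
Reactants: 27 mono-silyl ether
Product: 28 6α-TIPS ether
Conditions: TIPSOTf, 2,6-lutidine, CH2Cl2, 0 °C to rt
Reagents that add atoms: triisopropylsilyl triflate, CC(C)[Si](C(C)C)(C(C)C)OS(=O)(=O)C(F)(F)F
Why: Silylation with the triflate forces the hindered 6α-alcohol into a bulky ether, which must be in place before C1 is activated because a free O6 would close a bridging ether onto C1.

Step 17
Reactants: 28 fully protected ring B triether
Product: 29 C1 alcohol
Conditions: DDQ, CH2Cl2/pH 7 buffer, 0 °C
Reagents that add atoms: none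
Why: Oxidative cleavage of the PMB ether by DDQ (hydride abstraction, then hemiacetal hydrolysis) is orthogonal to the three silyl ethers and the two alkenes.

Step 18
Reactants: 29 C1 alcohol
Product: 30 C10 iodomethyl compound
Conditions: I2, PPh3, imidazole, toluene, 80 °C
Reagents that add atoms: iodine, II
Why: In the Garegg–Samuelsson (Appel-type) iodination the alkoxyphosphonium salt of the neopentyl alcohol is displaced by iodide on heating in a non-ionising solvent, where substitution is slow but rearrangement is held back.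

Step 19
Reactants: 30 allyl iodide compound
Product: 32 C2 aldehyde, via vicinal diol 31 (not isolated)
Conditions: OsO4 (cat.), NaIO4, 2,6-lutidine, dioxane/H2O, rt
Reagents that add atoms: sodium periodate, [Na+].[O-]I(=O)(=O)=O
Why: In the Lemieux–Johnson cleavage OsO4 dihydroxylates the monosubstituted allyl alkene far faster than the shielded tetrasubstituted C8=C9 bond, and periodate cuts diol 31 to the C2 aldehyde.

Step 20
Reactants: 32 iodo aldehyde
Product: 33 C2 carboxylic acid
Conditions: NaClO2, NaH2PO4, 2-methyl-2-butene, t-BuOH/H2O, rt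
Reagents that add atoms: sodium chlorite, [Na+].[O-]Cl=O
Why: Pinnick oxidation converts the aldehyde into the acid under buffered conditions, and the alkene scavenger keeps hypochlorous acid away from C8=C9 and from the iodide.

Step 21
Reactants: 33 iodo acid
Product: 35 ring B iodide bearing the C2 N-methoxy-N-methylamide (key-step precursor), via acyl imidazole 34 (not isolated)
Conditions: 1,1'-carbonyldiimidazole, CH2Cl2, rt; MeNH(OMe)·HCl, rt
Reagents that add atoms: N,O-dimethylhydroxylamine hydrochloride, CNOC.Cl
Why: Amide coupling through the acyl imidazole is mild and close to neutral, so the neopentyl iodide and the silyl ethers are not touched.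

Step 22
Reactants: 35 iodo amide
Product: 38 protected cis-decalin C2 ketone, via neopentyllithium 36 (not isolated), via chelated tetrahedral adduct 37 (not isolated)
Conditions: t-BuLi (2.1 equiv, rapid addition), Et2O/pentane, −78 °C; −78 to 0 °C; sat. aq. NH4Cl
Reagents that add atoms: none
Why: t-BuLi attacks the iodine of the primary iodide through an ate complex and gives neopentyllithium 36 within minutes at −78 °C while the second equivalent destroys t-BuI, and 36 has no β-hydrogen on quaternary C10 and cannot eliminate. The carbanion adds to the amide carbonyl in a 6-exo-trig closure of ring A (C1–C2), helped by the Thorpe–Ingold effect of quaternary C4 and C10 and by the cis placement of both arms on ring B. The closest known reaction type is the Parham-type cyclisation, that is halogen–lithium exchange followed by intramolecular acylation of an N-methoxy-N-methylamide. Lithium held between the alkoxide and methoxy oxygens keeps adduct 37 intact until the quench, so no ketone meets an organolithium and over-addition is excluded. No lasting stereocentre is formed, since the C2 centre of 37 is lost on collapse and C4, C5, C6 and C10 are spectators. The step needs chemoselectivity, exchange before carbonyl attack by t-BuLi, and this is secured by the much higher rate of iodine–lithium exchange at low temperature, by the neopentyl shielding of the amide and by a precursor that carries only silyl ethers and therefore no benzylic C–H.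

Step 23
Reactants: 38 decalin ketone
Product: 39 C12,C19 keto diol (6α-OTIPS kept)
Conditions: HF·pyridine, pyridine, THF, 0 °C to rt
Reagents that add atoms: none
Why: Desilylation is selective because buffered HF·pyridine removes the two primary TBS ethers while the hindered secondary TIPS ether stays.

Step 24
Reactants: 39 keto diol
Product: 40 C12 iodide with free C19–OH
Conditions: I2 (1.1 equiv), PPh3, imidazole, CH2Cl2, 0 °C
Reagents that add atoms: iodine, II
Why: Under kinetic control in this Garegg–Samuelsson iodination, only the unhindered C12 alkoxyphosphonium salt is displaced at 0 °C, and the neopentyl C19 alcohol is returned on work-up.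

Step 25
Reactants: 40 iodo alcohol
Product: 41 C19 acetate
Conditions: Ac2O, Et3N, DMAP (cat.), CH2Cl2, 0 °C
Reagents that add atoms: acetic anhydride, CC(=O)OC(C)=O
Why: DMAP-catalysed acetylation of the only free hydroxyl group places the acetate at C19 without any selectivity problem.

Step 26
Reactants: 41 iodo acetate; 42 4-bromofuran-2(5H)-one
Product: 44 butenolide ketone, via alkylzinc iodide 43 (not isolated)
Conditions: Zn dust, LiCl, THF, 40 °C; 42, Pd(dppf)Cl2 (5 mol %), THF, rt to 40 °C
Reagents that add atoms: none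
Why: In this Negishi coupling zinc insertion tolerates ketone and acetate, and the alkylzinc iodide couples with the β-bromobutenolide (C12–C13) under Pd(dppf)Cl2, whose wide bite angle favours reductive elimination over β-hydride loss.

Step 27
Reactants: 44 butenolide ketone
Product: 45 2α-alcohol (6α-OTIPS)
Conditions: NaBH4, MeOH/THF, −20 °C
Reagents that add atoms: none
Why: In this borohydride reduction the bulky 6α-OTIPS group sits equatorial and the cis-decalin folds so that axial C18 and C9 cover the α face of C2, so hydride should come from the convex β face and give the 2α-alcohol (2R), while butenolide and acetate are left alone as in the reduction of 3-oxo cardenolides.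

Step 28
Reactants: 45 mono-silyl ether
Product: 46 CNP0201970.1 (target)
Conditions: aq. HF, MeCN, 0 °C to rt
Reagents that add atoms: none
Why: Acidic fluoride desilylation frees the 6α-alcohol without the acyl migration or butenolide damage that basic fluoride might cause.

Compound list
1 | 2,3-dimethylbenzoic acid | Cc1cccc(C(=O)O)c1C | starting material
2 | (S)-2-(methoxymethyl)pyrrolidine | COC[C@@H]1CCCN1 | starting material
3 | 2,3-dimethylbenzoyl chloride | Cc1cccc(C(=O)Cl)c1C | intermediate
4 | (S)-(2,3-dimethylphenyl)[2-(methoxymethyl)pyrrolidin-1-yl]methanone | COC[C@@H]1CCCN1C(=O)c1cccc(C)c1C | intermediate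
5 | formaldehyde | C=O | starting material
6 | benzylic lithium compound of 4 (lithium on the ortho methyl carbon C11) | COC[C@@H]1CCCN1C(=O)c1cccc(C)c1C[Li] | intermediate
7 | (S)-[2-(2-hydroxyethyl)-3-methylphenyl][2-(methoxymethyl)pyrrolidin-1-yl]methanone | COC[C@@H]1CCCN1C(=O)c1cccc(C)c1CCO | intermediate
8 | TBS ether of 7 (C12–OTBS) | COC[C@@H]1CCCN1C(=O)c1cccc(C)c1CCO[Si](C)(C)C(C)(C)C | intermediate
9 | iodomethane | CI | starting material
10 | potassium amide enolate of the 1,4-dihydroarene (exocyclic C10=C1 enolate) | COC[C@@H]1CCCN1C(O[K])=C1C=CCC(C)=C1CCO[Si](C)(C)C(C)(C)C | intermediate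
11 | [(1S)-2-(2-TBSO-ethyl)-1,3-dimethylcyclohexa-2,5-dien-1-yl][(2S)-2-(methoxymethyl)pyrrolidin-1-yl]methanone (10S; 10β-CH3) | C1=CCC(C)=C(CCO[Si](C)(C)C(C)(C)C)[C@@]1(C)C(=O)N1CCC[C@H]1COC | intermediate
12 | [(1S)-2-(2-TBSO-ethyl)-1,3-dimethylcyclohexa-2,5-dien-1-yl]methanol (C1–OH) | C1=CCC(C)=C(CCO[Si](C)(C)C(C)(C)C)[C@@]1(C)CO | intermediate
13 | 4-methoxybenzyl ether of 12 | C1=CCC(C)=C(CCO[Si](C)(C)C(C)(C)C)[C@@]1(C)COCc1ccc(OC)cc1 | intermediate
14 | (4S)-3-(2-TBSO-ethyl)-4-[(4-methoxybenzyloxy)methyl]-2,4-dimethylcyclohexa-2,5-dien-1-one (C7 ketone) | C1=CC(=O)C(C)=C(CCO[Si](C)(C)C(C)(C)C)[C@@]1(C)COCc1ccc(OC)cc1 | intermediate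
15 | (1R,4S)-dienol of 14 (7α-OH, cis to the C1 CH2OPMB arm) | C1=C[C@@H](O)C(C)=C(CCO[Si](C)(C)C(C)(C)C)[C@@]1(C)COCc1ccc(OC)cc1 | intermediate
16 | propionic anhydride | CCC(=O)OC(=O)CC | starting material
17 | 7α-propionate of 15 | C1=C[C@@H](OC(=O)CC)C(C)=C(CCO[Si](C)(C)C(C)(C)C)[C@@]1(C)COCc1ccc(OC)cc1 | intermediate
18 | O-trimethylsilyl ketene acetal of 17 | C1=C[C@@H](OC(=CC)O[Si](C)(C)C)C(C)=C(CCO[Si](C)(C)C(C)(C)C)[C@@]1(C)COCc1ccc(OC)cc1 | intermediate
19 | trimethylsilyl ester of 20 | CC(C(=O)O[Si](C)(C)C)[C@H]1C=CC(C)=C(CCO[Si](C)(C)C(C)(C)C)[C@@]1(C)COCc1ccc(OC)cc1 | intermediate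
20 | ring B diene acid: C5 (5β-H) carries α-CH(CH3)CO2H (C4 epimers), C6=C7–C8=C9 diene, 10β-CH3, 10α-CH2OPMB | CC(C(=O)O)[C@H]1C=CC(C)=C(CCO[Si](C)(C)C(C)(C)C)[C@@]1(C)COCc1ccc(OC)cc1 | intermediate
21 | cis-fused 19,6α-lactone with 7β-SePh (C4 epimers) | CC1C(=O)O[C@H]2[C@H]([Se]c3ccccc3)C(C)=C(CCO[Si](C)(C)C(C)(C)C)[C@@](C)(COCc3ccc(OC)cc3)[C@@H]12 | intermediate
22 | cis-fused 19,6α-lactone, C7 methylene, C8=C9 alkene (C4 epimers) | CC1C(=O)O[C@H]2CC(C)=C(CCO[Si](C)(C)C(C)(C)C)[C@@](C)(COCc3ccc(OC)cc3)[C@@H]12 | intermediate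
23 | allyl bromide | C=CCBr | starting material
24 | lithium enolate of lactone 22 | CC1=C(O[Li])O[C@H]2CC(C)=C(CCO[Si](C)(C)C(C)(C)C)[C@@](C)(COCc3ccc(OC)cc3)[C@@H]12 | intermediate
25 | (4S)-4-allyl-4-methyl 19,6α-lactone (allyl syn to H5, methyl C18 syn to C10) | C=CC[C@]1(C)C(=O)O[C@H]2CC(C)=C(CCO[Si](C)(C)C(C)(C)C)[C@@](C)(COCc3ccc(OC)cc3)[C@@H]12 | intermediate
26 | diol: C19–OH and 6α-OH, C4 allyl/methyl, C1–OPMB, C12–OTBS | OC[C@@](C)(CC=C)[C@H]1[C@@H](O)CC(C)=C(CCO[Si](C)(C)C(C)(C)C)[C@@]1(C)COCc1ccc(OC)cc1 | intermediate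
27 | C19 TBS ether of 26 | CC(C)(C)[Si](C)(C)OC[C@@](C)(CC=C)[C@H]1[C@@H](O)CC(C)=C(CCO[Si](C)(C)C(C)(C)C)[C@@]1(C)COCc1ccc(OC)cc1 | intermediate
28 | 6α-TIPS ether of 27 | CC(C)(C)[Si](C)(C)OC[C@@](C)(CC=C)[C@H]1[C@@H](O[Si](C(C)C)(C(C)C)C(C)C)CC(C)=C(CCO[Si](C)(C)C(C)(C)C)[C@@]1(C)COCc1ccc(OC)cc1 | intermediate
29 | C1 alcohol (PMB removed) | CC(C)(C)[Si](C)(C)OC[C@@](C)(CC=C)[C@H]1[C@@H](O[Si](C(C)C)(C(C)C)C(C)C)CC(C)=C(CCO[Si](C)(C)C(C)(C)C)[C@@]1(C)CO | intermediate
30 | C10 iodomethyl compound with C4 allyl arm | CC(C)(C)[Si](C)(C)OC[C@@](C)(CC=C)[C@H]1[C@@H](O[Si](C(C)C)(C(C)C)C(C)C)CC(C)=C(CCO[Si](C)(C)C(C)(C)C)[C@@]1(C)CI | intermediate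
31 | vicinal diol from the allyl group of 30 (carbinol epimers) | CC(C)(C)[Si](C)(C)OC[C@@](C)(CC(O)CO)[C@H]1[C@@H](O[Si](C(C)C)(C(C)C)C(C)C)CC(C)=C(CCO[Si](C)(C)C(C)(C)C)[C@@]1(C)CI | intermediate
32 | iodo aldehyde (C2 aldehyde on the C4 arm) | CC(C)(C)[Si](C)(C)OC[C@@](C)(CC=O)[C@H]1[C@@H](O[Si](C(C)C)(C(C)C)C(C)C)CC(C)=C(CCO[Si](C)(C)C(C)(C)C)[C@@]1(C)CI | intermediate
33 | iodo acid (C2 carboxylic acid) | CC(C)(C)[Si](C)(C)OC[C@@](C)(CC(=O)O)[C@H]1[C@@H](O[Si](C(C)C)(C(C)C)C(C)C)CC(C)=C(CCO[Si](C)(C)C(C)(C)C)[C@@]1(C)CI | intermediate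
34 | acyl imidazole of 33 | CC(C)(C)[Si](C)(C)OC[C@@](C)(CC(=O)n2ccnc2)[C@H]1[C@@H](O[Si](C(C)C)(C(C)C)C(C)C)CC(C)=C(CCO[Si](C)(C)C(C)(C)C)[C@@]1(C)CI | intermediate
35 | key-step precursor: ring B cyclohexene with 10α-CH2I, 10β-CH3, 5β-H, 6α-OTIPS, C9 CH2CH2OTBS and the (4S) arm C(CH3)(CH2OTBS)CH2C(O)N(OMe)Me | CC(C)(C)[Si](C)(C)OC[C@@](C)(CC(=O)N(C)OC)[C@H]1[C@@H](O[Si](C(C)C)(C(C)C)C(C)C)CC(C)=C(CCO[Si](C)(C)C(C)(C)C)[C@@]1(C)CI | intermediate
36 | neopentyllithium from 35 (C1–Li) | CC(C)(C)[Si](C)(C)OC[C@@](C)(CC(=O)N(C)OC)[C@H]1[C@@H](O[Si](C(C)C)(C(C)C)C(C)C)CC(C)=C(CCO[Si](C)(C)C(C)(C)C)[C@@]1(C)C[Li] | intermediate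
37 | lithium-chelated tetrahedral adduct at C2 | CC(C)(C)[Si](C)(C)OC[C@@]1(C)CC(O[Li])(N(C)OC)C[C@]2(C)C(CCO[Si](C)(C)C(C)(C)C)=C(C)C[C@H](O[Si](C(C)C)(C(C)C)C(C)C)[C@H]12 | intermediate
38 | protected cis-decalin C2 ketone (C19–OTBS, C12–OTBS, 6α-OTIPS) | CC(C)(C)[Si](C)(C)OC[C@@]1(C)CC(=O)C[C@]2(C)C(CCO[Si](C)(C)C(C)(C)C)=C(C)C[C@H](O[Si](C(C)C)(C(C)C)C(C)C)[C@H]12 | intermediate
39 | keto diol (C12–OH, C19–OH, 6α-OTIPS) | OC[C@@]1(C)CC(=O)C[C@]2(C)C(CCO)=C(C)C[C@H](O[Si](C(C)C)(C(C)C)C(C)C)[C@H]12 | intermediate
40 | C12 iodide, C19–OH | OC[C@@]1(C)CC(=O)C[C@]2(C)C(CCI)=C(C)C[C@H](O[Si](C(C)C)(C(C)C)C(C)C)[C@H]12 | intermediate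
41 | C12 iodide, C19 acetate | CC(=O)OC[C@@]1(C)CC(=O)C[C@]2(C)C(CCI)=C(C)C[C@H](O[Si](C(C)C)(C(C)C)C(C)C)[C@H]12 | intermediate
42 | 4-bromofuran-2(5H)-one | O=C1C=C(Br)CO1 | starting material
43 | C12 alkylzinc iodide | CC(=O)OC[C@@]1(C)CC(=O)C[C@]2(C)C(CC[Zn]I)=C(C)C[C@H](O[Si](C(C)C)(C(C)C)C(C)C)[C@H]12 | intermediate
44 | 2-oxo butenolide, C19 acetate, 6α-OTIPS | CC(=O)OC[C@@]1(C)CC(=O)C[C@]2(C)C(CCC3=CC(=O)OC3)=C(C)C[C@H](O[Si](C(C)C)(C(C)C)C(C)C)[C@H]12 | intermediate
45 | 2α-alcohol, 6α-OTIPS | CC(=O)OC[C@@]1(C)C[C@H](O)C[C@]2(C)C(CCC3=CC(=O)OC3)=C(C)C[C@H](O[Si](C(C)C)(C(C)C)C(C)C)[C@H]12 | intermediate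
46 | CNP0201970.1, (2R,4S,5S,6S,10S)-19-acetoxy-2α,6α-dihydroxy-5β-labd-8,13-dien-15,16-olide | CC(=O)OC[C@@]1(C)C[C@H](O)C[C@]2(C)C(CCC3=CC(=O)OC3)=C(C)C[C@H](O)[C@H]12 | target

Total step count: 28. Longest linear sequence: 28 (the route is linear, and every other component is purchased).

Steps most likely to fail

1. Step 22. Ring closure may lose out to three processes: proton transfer from C3–H to the neopentyllithium, direct attack of t-BuLi on the amide, or base-induced loss of the N-methoxy group. The fallback sets out from iodo aldehyde 32. Samarium diiodide SmI2 in THF with HMPA should close the same C1–C2 bond by an intramolecular Barbier reaction under non-basic conditions and give the protected decalin-2-ol F1. Either C2 epimer serves. Dess–Martin oxidation of this alcohol comes back to the route at ketone 38.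

2. Step 11. The selenium electrophile may engage the more electron-rich C8=C9 bond, the seleniranium ion may open at allylic C7, or the allylic selenide may shift or be lost on handling. The fallback sets out from diene acid 20.
   - A Jacobsen–Katsuki epoxidation with [N,N'-bis(3,5-di-tert-butylsalicylidene)cyclohexane-1,2-diaminato]MnCl (the matched enantiomer) and NaOCl accepts cis-disubstituted conjugated alkenes and rejects tetrasubstituted ones. It should epoxidise C6=C7 on the β face, anti to the C5 side chain, to give the 6β,7β-epoxy acid F2.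
   - Mild acid (PPTS) opens the epoxide in 5-exo fashion with inversion at C6 to give the 7β-hydroxy lactone F3.
   - Acetylation gives the allylic acetate F4.
   - Hydrogenolysis with Pd(PPh3)4 and Bu3SnH places hydride at the less hindered allyl terminus C7 and comes back to the route at lactone 22.

3. Step 5. Hydride delivery to the carbonyl on quaternary C10 may stall, or the hemiaminal may collapse by C–O instead of C–N cleavage. The fallback sets out from diene amide 11. Iodine in THF/H2O should bring about an amide-assisted iodolactonisation that expels the auxiliary and gives the bridged iodolactone F5. Zinc in acetic acid regenerates the alkene by reductive elimination and frees the dienyl carboxylic acid F6. LiAlH4 reduction comes back to the route at alcohol 12.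

Further compounds
F1 | step 22 | protected cis-decalin-2-ol (C2 epimers; C19–OTBS, C12–OTBS, 6α-OTIPS) | CC(C)(C)[Si](C)(C)OC[C@@]1(C)CC(O)C[C@]2(C)C(CCO[Si](C)(C)C(C)(C)C)=C(C)C[C@H](O[Si](C(C)C)(C(C)C)C(C)C)[C@H]12
F2 | step 11 | 6β,7β-epoxy acid (C4 epimers) | CC(C(=O)O)[C@H]1[C@@H]2O[C@@H]2C(C)=C(CCO[Si](C)(C)C(C)(C)C)[C@@]1(C)COCc1ccc(OC)cc1
F3 | step 11 | 7β-hydroxy 19,6α-lactone (C4 epimers) | CC1C(=O)O[C@H]2[C@H](O)C(C)=C(CCO[Si](C)(C)C(C)(C)C)[C@@](C)(COCc3ccc(OC)cc3)[C@@H]12
F4 | step 11 | 7β-acetoxy 19,6α-lactone (C4 epimers) | CC1C(=O)O[C@H]2[C@H](OC(C)=O)C(C)=C(CCO[Si](C)(C)C(C)(C)C)[C@@](C)(COCc3ccc(OC)cc3)[C@@H]12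
F5 | step 5 | bridged 1,6α-iodolactone (5β-iodide) | O=C1O[C@H]2CC(C)=C(CCO[Si](C)(C)C(C)(C)C)[C@]1(C)[C@@H]2I
F6 | step 5 | (1S)-2-(2-TBSO-ethyl)-1,3-dimethylcyclohexa-2,5-diene-1-carboxylic acid | C1=CCC(C)=C(CCO[Si](C)(C)C(C)(C)C)[C@@]1(C)C(=O)O
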